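Remark on the chemistry: 2,4-dihydroxy-6-methylbenzoic acid (1) is taken as the purchasable source of ring A, because its carboxyl group is already in place and can be carried as an allyl ester. Compounds 12, 14, 15, 17, 19 and 20 are handled as stereoisomer mixtures, since their enolisable centres disappear on aromatisation. Ring positions are numbered as in the benzoates (ring B: C1 bears CO2Me; ring A: C1 bears the depside carbonyl). Chain carbons of 19 run from C1 (ester) to C8.

## Analysis of the target

Target 22 is a depside: two benzene rings joined by one aryl ester, with no stereocentre and no ring fusion. Ring A is a 3-formyl-2,4-dihydroxy-6-methylbenzoyl unit, so its carbonyl at C1 lies between the C2 hydroxyl and the C6 methyl, and the aldehyde at C3 lies between two hydroxyls. Ring B is hexasubstituted: C1 CO2Me, C2 OH, C3 Me, C4 OH, C5 O-aroyl, C6 Me. The sensitive groups are the aldehyde, the electron-rich phenols and the depside ester. With a free ring A C2 hydroxyl the depside ester is a salicylate-type aryl ester that alcohols and bases cleave easily, and it sits next to the free ring B C4 hydroxyl, to which the acyl group can migrate. The difficulty is regiochemistry and congestion: a fully substituted ring B has to be made, and an ester has to be formed between an acid with two ortho substituents and an oxygen with two ortho substituents, at C5 and not at C4 or C2. The strategy rests on the match between ring B atoms C1 to C6 and chain carbons C2 to C7 of a methyl 4-methyl-3,5,7-trioxooctanoate. In that chain the future C5 oxygen sits on an sp3 carbon between two ketones, so the hindered C–O bond can be made by substitution before the ring exists.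

## Retrosynthetic reasoning

Benzyl ethers. Target 22 is traced back to its ring A di-O-benzyl ether 21. The benzyl ethers mask the two ring A phenols through all steps that use base or heat and leave under neutral conditions, so the last step touches neither the depside ester nor the methyl ester.

Ring B C1–C6 bond. In 21 the bond between the ester-bearing carbon and the neighbouring methyl-bearing carbon of ring B is cut, and the three enol-derived double bonds are returned to ketones. This gives the open-chain triketo ester 19. The cut is made here because the C2 methylene of 19 is activated by two carbonyl groups and the C7 ketone is the only carbonyl six atoms away, so one aldol closure sets all six substituents of ring B. The forward reaction must close from C2 to C7, lose water and leave the aroyl group on its oxygen.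

Methyl ester. The β-keto ester end of 19 is traced to the dioxinone 17, a masked acylketene (18). The dioxinone survives the enolate, chlorination and substitution steps that a free β-keto ester would complicate, and it is opened at the end by heat and the alcohol that supplies the methoxy group.

C–O bond at chain C6. The ester oxygen–carbon bond of 17 is cut to give the chloro diketone 15 and the carboxylate 16 of the ring A acid 7. The hindered acid reacts through its oxygen at an activated sp3 carbon, so no attack on a crowded carbonyl and no choice between phenolic hydroxyls is involved.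

C–Cl bond. Chloride 15 comes from the diketone 14 by electrophilic chlorination at the methylene carbon between the two ketones, its most enolised position.

Carbon chain. Diketone 14 is cut at the bond between its terminal acetyl group and the methylene carbon, giving the keto-dioxinone 12 and an acetyl donor. Compound 12 is cut in the same way to the ethyl dioxinone 10, and 10 is cut at its methyl branch to the commercial dioxinone 8. Each bond is made by an enolate of the dioxinone series, which places the branch methyl (ring B C3 methyl) before the chain is extended.

Ring A acid. Acid 7 is traced to its allyl ester 6, because an allyl ester is cleaved at the allyl carbon and the hindered carbonyl is not attacked. Compound 6 comes from the phenol 5 by O-benzylation. Aldehyde 5 comes from 3 by formylation ortho to the only free phenol, for which C3 is the single open ortho position. Compound 3 comes from 2 by selective benzylation of the C4 hydroxyl, and 2 from acid 1.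

## Alternatives that were turned down

Alternative 1: Ring A is built by a Danheiser benzannulation on a finished ring B. The disconnection cuts ring A at C1–C2, C2–C3, C4–C5 and C5–C6. This leads to the diazo enone ester A2 of the ring B phenol A4 and to the siloxyalkyne A3, which carries the formyl carbon as a diethyl acetal. In the forward step irradiation of A2 would trigger a Wolff rearrangement to a vinylketene. This would add A3, and ring opening and 6π closure on heating would give the depside A1 (ring A C2 hydroxyl free, C3 acetal, C4 silyl ether).
- For: the positions of the two oxygens and of the formyl carbon on ring A follow from the mechanism, no formylation is needed, and the assembly is convergent.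
- Against: A4 is itself a hexasubstituted arene with one differentiated hydroxyl, so the main structural problem of the target is moved into a separate sequence. A4 then has to be esterified at its crowded oxygen. The cascade needs heat while A1 already carries a free hydroxyl ortho to the depside carbonyl. Silyl, acetal and benzyl groups must all be removed afterwards.
- Comparison: on regiocontrol in ring A this route is stronger than the chosen one, which relies on a directed formylation (step 3). The chosen route makes ring B in one closure, forms the hindered C–O bond at an sp3 carbon and ends with a single deprotection.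

Alternative 2: Ring A is folded from a tetraketide chain attached to ring B. The disconnection cuts ring A at C1–C6 and leads to the aryl 3,5,7-trioxooctanoate A6, the ester of phenol A4. Mild base would close chain C2 onto the C7 ketone and give the deformyl depside A5.
- For: the unbranched triketo chain is the best precedented substrate for this aldol aromatisation, and on that point this route is stronger than the chosen one.
- Against: A4 is needed again. A6 is an aryl β-keto ester, which under the base of the aldol step can expel the ring B phenoxide by ketene formation or by lactonisation to a pyranone. The aldehyde must then be introduced on ring A at C3 in competition with C5, followed by debenzylation.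
- Comparison: the chosen route carries the aldehyde from the start, uses methoxide-level leaving-group ability at the β-keto ester and builds ring B instead of presupposing it.

Alternative 3: Ring B is built by a Diels–Alder reaction. The disconnection cuts ring B at C1–C2 and C5–C6 and leads to the acyloxy bis(silyloxy)diene A8 and methyl but-2-ynoate A9. Cycloaddition, then loss of the C1 alkoxy group and of the silyl groups on acidic work-up, would give A7, the target with ring A benzyl ethers and the aldehyde as a dioxolane.
- For: like the chosen route it fixes the C5 oxygen before the ring exists, the polarities of diene and dienophile match the required regiochemistry, and the path to the ring-forming step is as short or shorter.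
- Against: A8 must be made by double enol silylation with strong base next to the aroyl ester, which invites acyl transfer. The aldehyde therefore has to be masked and unmasked. A8 is substituted at every carbon and A9 is a β-substituted, sluggish dienophile, so an intermolecular reaction at high temperature is asked of a labile silyl diene.
- Comparison: the chosen route closes the ring intramolecularly under mild base and tolerates the free aldehyde.

Key step: step 12

## Route

Step 1
Reactants: 1 2,4-dihydroxy-6-methylbenzoic acid
Product: 2 allyl 2,4-dihydroxy-6-methylbenzoate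
Conditions: allyl bromide (1.1 equiv), KHCO3 (1.2 equiv), DMF, rt
Reagents that add atoms: allyl bromide, C=CCBr
Why: O-alkylation of the carboxylate; hydrogen carbonate deprotonates only the acid, so the phenols stay free, and room temperature avoids decarboxylation of 1.

Step 2
Reactants: 2 allyl 2,4-dihydroxy-6-methylbenzoate
Product: 3 allyl 4-(benzyloxy)-2-hydroxy-6-methylbenzoate
Conditions: BnBr (1.05 equiv), K2CO3 (1.5 equiv), acetone, reflux
Reagents that add atoms: benzyl bromide, BrCc1ccccc1
Why: Williamson ether synthesis; the C4 hydroxyl, para to the ester, is the more acidic and accessible one, while the C2 hydroxyl is tied up in a hydrogen bond to the ester carbonyl.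

Step 3
Reactants: 3 allyl 4-(benzyloxy)-2-hydroxy-6-methylbenzoate
Product: 5 allyl 4-(benzyloxy)-3-formyl-2-hydroxy-6-methylbenzoate, via hydroxymethyl phenol 4 (not isolated)
Conditions: MgCl2 (2 equiv), Et3N (4 equiv), (CH2O)n (6 equiv), MeCN, reflux; then 1 M HCl
Reagents that add atoms: paraformaldehyde (as formaldehyde), C=O
Why: Casnati–Skattebøl ortho-formylation: the magnesium phenoxide delivers formaldehyde to its ortho carbon through a six-membered transition state and the resulting benzylic alkoxide 4 is oxidised by hydride transfer to a second formaldehyde; C3 is the only free position ortho to the free phenol, so the regiochemistry is fixed by the mechanism.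

Step 4
Reactants: 5 allyl 4-(benzyloxy)-3-formyl-2-hydroxy-6-methylbenzoate
Product: 6 allyl 2,4-bis(benzyloxy)-3-formyl-6-methylbenzoate
Conditions: BnBr (1.3 equiv), Cs2CO3 (1.5 equiv), DMF, 50 °C
Reagents that add atoms: benzyl bromide, BrCc1ccccc1
Why: Williamson ether synthesis; the phenol between ester and aldehyde is acidic and its cesium salt in DMF is reactive enough to be alkylated despite the crowding; the aldehyde is not enolisable.

Step 5
Reactants: 6 allyl 2,4-bis(benzyloxy)-3-formyl-6-methylbenzoate
Product: 7 2,4-bis(benzyloxy)-3-formyl-6-methylbenzoic acid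
Conditions: Pd(PPh3)4 (3 mol%), TolSO2Na (1.2 equiv), THF/MeOH, rt; then 1 M HCl
Reagents that add atoms: none
Why: Tsuji–Trost deallylation: zerovalent palladium ionises the allyl ester to a pi-allyl complex that the sulfinate captures, so the bond is cut at the allyl carbon and the hindered carbonyl, the benzyl ethers and the aldehyde are not touched.

Step 6
Reactants: 8 2,2,6-trimethyl-4H-1,3-dioxin-4-one
Product: 10 6-ethyl-2,2-dimethyl-4H-1,3-dioxin-4-one, via lithium dienolate 9 (not isolated)
Conditions: LiN(iPr)2 (1.1 equiv), THF, −78 °C; MeI (1.5 equiv), DMPU, −78 to −40 °C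
Reagents that add atoms: iodomethane, CI
Why: Deprotonation of the C6 methyl gives the vinylogous ester enolate 9, which is alkylated at its exocyclic gamma carbon by the soft alkyl iodide.

Step 7
Reactants: 10 6-ethyl-2,2-dimethyl-4H-1,3-dioxin-4-one
Product: 12 2,2-dimethyl-6-(3-oxobutan-2-yl)-4H-1,3-dioxin-4-one, via lithium dienolate 11 (not isolated)
Conditions: LiN(SiMe3)2 (2.1 equiv), THF, −78 °C; AcCl (1.0 equiv), −78 °C; then aq. NH4Cl
Reagents that add atoms: acetyl chloride, CC(Cl)=O
Why: Vinylogous Claisen-type C-acylation of dienolate 11 at the gamma carbon; the second equivalent of base takes up the more acidic product so that it does not quench unreacted enolate.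

Step 8
Reactants: 12 2,2-dimethyl-6-(3-oxobutan-2-yl)-4H-1,3-dioxin-4-one
Product: 14 6-(3,5-dioxohexan-2-yl)-2,2-dimethyl-4H-1,3-dioxin-4-one, via dilithium dianion 13 (not isolated)
Conditions: LiN(iPr)2 (2.3 equiv), THF, −78 °C; MeC(O)N(OMe)Me (1.2 equiv), −78 to −20 °C; then 1 M HCl
Reagents that add atoms: N-methoxy-N-methylacetamide, CC(=O)N(C)OC
Why: Claisen condensation of a dianion: the doubly activated C–H is removed first and the methyl ketone second, and the more reactive terminal enolate carbon attacks the Weinreb amide, whose chelated adduct holds until the acidic work-up.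

Step 9
Reactants: 14 6-(3,5-dioxohexan-2-yl)-2,2-dimethyl-4H-1,3-dioxin-4-one
Product: 15 6-(4-chloro-3,5-dioxohexan-2-yl)-2,2-dimethyl-4H-1,3-dioxin-4-one
Conditions: NCS (1.0 equiv), CH2Cl2, 0 °C
Reagents that add atoms: N-chlorosuccinimide, ClN1C(=O)CCC1=O
Why: Electrophilic alpha-chlorination of a 1,3-diketone; the methylene carbon between the two ketones (C4 of the hexanyl chain) belongs to the most enolised and most nucleophilic unit, and one equivalent of a mild chlorine donor without base limits reaction at the methyl-bearing carbon and at the dioxinone ring.

Step 10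
Reactants: 15 6-(4-chloro-3,5-dioxohexan-2-yl)-2,2-dimethyl-4H-1,3-dioxin-4-one; 7 2,4-bis(benzyloxy)-3-formyl-6-methylbenzoic acid
Product: 17 5-(2,2-dimethyl-4-oxo-4H-1,3-dioxin-6-yl)-2,4-dioxohexan-3-yl 2,4-bis(benzyloxy)-3-formyl-6-methylbenzoate, via cesium carboxylate 16 (not isolated)
Conditions: 7, Cs2CO3 (0.5 equiv), DMF, rt; then 15, 0 °C to rt
Reagents that add atoms: none
Why: SN2 displacement of a 2-chloro-1,3-diketone by a carboxylate, the reaction type by which 3-acyloxypentane-2,4-diones are made; the two flanking carbonyl groups activate the carbon, the hindered acid reacts through its unhindered oxygen, and the weakly basic carboxylate should not trigger cyclisation of the diketo-dioxinone.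

Step 11
Reactants: 17 5-(2,2-dimethyl-4-oxo-4H-1,3-dioxin-6-yl)-2,4-dioxohexan-3-yl 2,4-bis(benzyloxy)-3-formyl-6-methylbenzoate
Product: 19 methyl 6-[2,4-bis(benzyloxy)-3-formyl-6-methylbenzoyloxy]-4-methyl-3,5,7-trioxooctanoate, via acylketene 18 (not isolated)
Conditions: MeOH (10 equiv), toluene, 110 °C, sealed tube; used crude
Reagents that add atoms: methanol, CO
Why: Thermal retro-[4+2] of the dioxinone releases acetone and the acylketene 18, which the excess alcohol captures as the beta-keto ester; the medium is neutral, so the aroyl ester, the benzyl ethers and the aldehyde should pass unchanged.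

Step 12
Reactants: 19 methyl 6-[2,4-bis(benzyloxy)-3-formyl-6-methylbenzoyloxy]-4-methyl-3,5,7-trioxooctanoate
Product: 21 methyl 5-[2,4-bis(benzyloxy)-3-formyl-6-methylbenzoyloxy]-2,4-dihydroxy-3,6-dimethylbenzoate, via cyclic aldol 20 (not isolated)
Conditions: Cs2CO3 (1.5 equiv), MeCN, 0 °C to rt, argon; then 1 M HCl, THF, rt
Reagents that add atoms: none
Why: Carbonate generates the enolates of 19, which interconvert by proton transfer, and the C2 carbanion, stabilised by the ester and the C3 ketone, adds to the C7 methyl ketone to give the cyclic aldol 20. This closure is a 6-(enolendo)-exo-trig aldol that forms the ring B C1–C6 bond, and the closest known reaction type is the biomimetic aldol aromatisation of 3,5,7-triketo esters to 2,4-dihydroxybenzoates. E1cB loss of water across chain C2–C7, completed by the acid treatment, and enolisation of the C3 and C5 ketones with the hydrogens on C4 and C6 give the arene, so the stereocentres of 19 and 20 vanish and no new stereocentre remains. The step needs C2 and not the C8 methyl to act as the nucleophile, which the much greater acidity of the doubly activated C2 methylene secures, and a Claisen-type attack of C6 on the ester C1 would give a quaternary centre that cannot aromatise and should revert. It also needs the aroyl group to stay on the chain C6 oxygen: the aroyl carbonyl is flanked by a benzyloxy and a methyl group, and a shift to a neighbouring enolate oxygen would exchange a beta-diketonate for a less stabilised alpha-oxido enol ester. After aromatisation the more stable phenoxide is the one at C4, para to the methyl ester, so base equilibration should also hold the acyl group on the C5 oxygen. The benzyl ether at C2 of ring A blocks salicylate-type expulsion of the ring B oxygen, the aprotic medium keeps alkoxide away from the depside ester, and the non-enolisable aldehyde between two benzyloxy groups stays a spectator.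

Step 13
Reactants: 21 methyl 5-[2,4-bis(benzyloxy)-3-formyl-6-methylbenzoyloxy]-2,4-dihydroxy-3,6-dimethylbenzoate
Product: 22 methyl 5-(3-formyl-2,4-dihydroxy-6-methylbenzoyloxy)-2,4-dihydroxy-3,6-dimethylbenzoate
Conditions: H2 (1 atm), Pd/C (10 wt%), EtOAc, rt
Reagents that add atoms: none
Why: Catalytic hydrogenolysis of the two aryl benzyl ethers; a neutral, non-alcoholic solvent protects the depside ester, and the aldehyde, flanked by two oxygen substituents and hydrogen-bonded once the phenols are free, should be reduced much more slowly than the ethers are cleaved.

## Compound list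

1 | 2,4-dihydroxy-6-methylbenzoic acid (orsellinic acid) | Cc1cc(O)cc(O)c1C(=O)O | starting material
2 | allyl 2,4-dihydroxy-6-methylbenzoate | Cc1cc(O)cc(O)c1C(=O)OCC=C | intermediate
3 | allyl 4-(benzyloxy)-2-hydroxy-6-methylbenzoate | Cc1cc(OCc2ccccc2)cc(O)c1C(=O)OCC=C | intermediate
4 | allyl 4-(benzyloxy)-2-hydroxy-3-(hydroxymethyl)-6-methylbenzoate (present as its magnesium salt, not isolated) | Cc1cc(OCc2ccccc2)c(CO)c(O)c1C(=O)OCC=C | intermediate
5 | allyl 4-(benzyloxy)-3-formyl-2-hydroxy-6-methylbenzoate | Cc1cc(OCc2ccccc2)c(C=O)c(O)c1C(=O)OCC=C | intermediate
6 | allyl 2,4-bis(benzyloxy)-3-formyl-6-methylbenzoate | Cc1cc(OCc2ccccc2)c(C=O)c(OCc2ccccc2)c1C(=O)OCC=C | intermediate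
7 | 2,4-bis(benzyloxy)-3-formyl-6-methylbenzoic acid | Cc1cc(OCc2ccccc2)c(C=O)c(OCc2ccccc2)c1C(=O)O | intermediate
8 | 2,2,6-trimethyl-4H-1,3-dioxin-4-one | CC1=CC(=O)OC(C)(C)O1 | starting material
9 | lithium 2,2-dimethyl-6-methylidene-6H-1,3-dioxin-4-olate (dienolate of 8, not isolated) | C=C1C=C([O-])OC(C)(C)O1.[Li+] | intermediate
10 | 6-ethyl-2,2-dimethyl-4H-1,3-dioxin-4-one | CCC1=CC(=O)OC(C)(C)O1 | intermediate
11 | lithium 6-ethylidene-2,2-dimethyl-6H-1,3-dioxin-4-olate (dienolate of 10, geometry not defined, not isolated) | CC=C1C=C([O-])OC(C)(C)O1.[Li+] | intermediate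
12 | 2,2-dimethyl-6-(3-oxobutan-2-yl)-4H-1,3-dioxin-4-one (racemic) | CC(C(C)=O)C1=CC(=O)OC(C)(C)O1 | intermediate
13 | dilithium dianion of 12 (dienolate and methyl ketone enolate, not isolated) | C=C([O-])C(C)=C1C=C([O-])OC(C)(C)O1.[Li+].[Li+] | intermediate
14 | 6-(3,5-dioxohexan-2-yl)-2,2-dimethyl-4H-1,3-dioxin-4-one (racemic) | CC(C(=O)CC(C)=O)C1=CC(=O)OC(C)(C)O1 | intermediate
15 | 6-(4-chloro-3,5-dioxohexan-2-yl)-2,2-dimethyl-4H-1,3-dioxin-4-one (stereoisomer mixture) | CC(C(=O)C(Cl)C(C)=O)C1=CC(=O)OC(C)(C)O1 | intermediate
16 | cesium 2,4-bis(benzyloxy)-3-formyl-6-methylbenzoate (not isolated) | Cc1cc(OCc2ccccc2)c(C=O)c(OCc2ccccc2)c1C(=O)[O-].[Cs+] | intermediate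
17 | 5-(2,2-dimethyl-4-oxo-4H-1,3-dioxin-6-yl)-2,4-dioxohexan-3-yl 2,4-bis(benzyloxy)-3-formyl-6-methylbenzoate (stereoisomer mixture) | CC(C(=O)C(OC(=O)c1c(C)cc(OCc2ccccc2)c(C=O)c1OCc1ccccc1)C(C)=O)C1=CC(=O)OC(C)(C)O1 | intermediate
18 | 5-methyl-2,4,6,8-tetraoxooct-7-en-3-yl 2,4-bis(benzyloxy)-3-formyl-6-methylbenzoate (acylketene, not isolated) | O=C=CC(=O)C(C)C(=O)C(OC(=O)c1c(C)cc(OCc2ccccc2)c(C=O)c1OCc1ccccc1)C(C)=O | intermediate
19 | methyl 6-[2,4-bis(benzyloxy)-3-formyl-6-methylbenzoyloxy]-4-methyl-3,5,7-trioxooctanoate (stereoisomer mixture) | COC(=O)CC(=O)C(C)C(=O)C(OC(=O)c1c(C)cc(OCc2ccccc2)c(C=O)c1OCc1ccccc1)C(C)=O | intermediate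
20 | methyl 5-[2,4-bis(benzyloxy)-3-formyl-6-methylbenzoyloxy]-6-hydroxy-3,6-dimethyl-2,4-dioxocyclohexane-1-carboxylate (stereoisomer mixture, not isolated) | COC(=O)C1C(=O)C(C)C(=O)C(OC(=O)c2c(C)cc(OCc3ccccc3)c(C=O)c2OCc2ccccc2)C1(C)O | intermediate
21 | methyl 5-[2,4-bis(benzyloxy)-3-formyl-6-methylbenzoyloxy]-2,4-dihydroxy-3,6-dimethylbenzoate | COC(=O)c1c(C)c(OC(=O)c2c(C)cc(OCc3ccccc3)c(C=O)c2OCc2ccccc2)c(O)c(C)c1O | intermediate
22 | methyl 5-(3-formyl-2,4-dihydroxy-6-methylbenzoyloxy)-2,4-dihydroxy-3,6-dimethylbenzoate | COC(=O)c1c(C)c(OC(=O)c2c(C)cc(O)c(C=O)c2O)c(O)c(C)c1O | target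

## Step count and least certain steps

Total: 13 steps. Longest linear sequence: 9 steps (steps 1 to 5 and 10 to 13). The dioxinone branch runs over 8 steps (steps 6 to 13).

Step 12 (key step). The aldol may be slow, because the most acidic hydrogen, on chain C6, draws the C7 carbonyl into a diketonate. During that time two side reactions can compete: acyl transfer from the C6 oxygen, and lactonisation of the C5 enol oxygen onto the methyl ester. After aromatisation the acyl group may also move to the neighbouring C4 oxygen. Fallback: the ester bond is made after ring B, by classical depside esterification, setting out from 14. Heating 14 with methanol in toluene should give methyl 4-methyl-3,5,7-trioxooctanoate F1, and base then acid should close it to methyl 2,4-dihydroxy-3,6-dimethylbenzoate F2. Rieche formylation (Cl2CHOMe, TiCl4) at C5, the only free ring position, should give methyl 5-formyl-2,4-dihydroxy-3,6-dimethylbenzoate F3. Dakin oxidation should give methyl 2,4,5-trihydroxy-3,6-dimethylbenzoate F4, which is air-sensitive and handled under argon. Acylation of F4 with acid 7 through its mixed trifluoroacetic anhydride should favour the C5 hydroxyl, the most electron-rich one and neither chelated nor para to the ester, and the route comes back at 21.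

Step 9. Chlorination may occur at the methyl-bearing carbon next to the dioxinone or at C5 of the dioxinone ring, or a second chlorine may be introduced, since three enolisable positions are present. The chloride that results may also react slowly in step 10 if it rests as its enolate. Fallback: setting out from 14, Regitz diazo transfer (4-acetamidobenzenesulfonyl azide, Et3N, MeCN, 0 °C) can only go to completion at the methylene carbon and should give 6-(4-diazo-3,5-dioxohexan-2-yl)-2,2-dimethyl-4H-1,3-dioxin-4-one F5. Rh2(OAc)4-catalysed O–H insertion of acid 7 should then give 17 directly, where the route is rejoined without 15 and 16.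

Step 11. The acylketene may be captured by the enol oxygen of the neighbouring ketone (pyranone formation) before the alcohol reaches it, or the aroyl group may shift at 110 °C. Fallback: setting out from 17, the ring is closed on the dioxinone itself. Et3N in CH2Cl2 at room temperature should bring about the vinylogous aldol aromatisation to 7-hydroxy-2,2,5,8-tetramethyl-4-oxo-4H-1,3-benzodioxin-6-yl 2,4-bis(benzyloxy)-3-formyl-6-methylbenzoate F6. Opening of its acetonide lactone with K2CO3 in methanol should give 21, where the route is rejoined.

Step 3. The formylation may stall, because the magnesium phenoxide is chelated by the ester and the reacting carbon lies between two oxygen substituents. The hydroxymethyl intermediate may also condense with a second arene. Fallback: the order is changed, setting out from 2. Rieche formylation (Cl2CHOMe, TiCl4, CH2Cl2, −10 °C) of the free resorcinol should give allyl 3-formyl-2,4-dihydroxy-6-methylbenzoate F7, to be separated from any isomer formylated at C5. Double benzylation (BnBr, Cs2CO3, DMF) then leads back to 6.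

Step 13. The aldehyde may be reduced further to the hydroxymethyl or methyl group before both ethers are cleaved, and the product is sensitive to alcohols and base. Fallback: setting out from 21, the ethers are cleaved by a Lewis acid instead of by hydrogen. BCl3 with pentamethylbenzene as benzyl cation scavenger in CH2Cl2 at −78 °C should give 22 directly, and no new intermediate is made.

## Further compounds

F1 | step 12 | methyl 4-methyl-3,5,7-trioxooctanoate | COC(=O)CC(=O)C(C)C(=O)CC(C)=O
F2 | step 12 | methyl 2,4-dihydroxy-3,6-dimethylbenzoate | COC(=O)c1c(C)cc(O)c(C)c1O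
F3 | step 12 | methyl 5-formyl-2,4-dihydroxy-3,6-dimethylbenzoate | COC(=O)c1c(C)c(C=O)c(O)c(C)c1O
F4 | step 12 | methyl 2,4,5-trihydroxy-3,6-dimethylbenzoate | COC(=O)c1c(C)c(O)c(O)c(C)c1O
F5 | step 9 | 6-(4-diazo-3,5-dioxohexan-2-yl)-2,2-dimethyl-4H-1,3-dioxin-4-one | CC(C(=O)C(=[N+]=[N-])C(C)=O)C1=CC(=O)OC(C)(C)O1
F6 | step 11 | 7-hydroxy-2,2,5,8-tetramethyl-4-oxo-4H-1,3-benzodioxin-6-yl 2,4-bis(benzyloxy)-3-formyl-6-methylbenzoate | CC1(C)OC(=O)c2c(C)c(OC(=O)c3c(C)cc(OCc4ccccc4)c(C=O)c3OCc3ccccc3)c(O)c(C)c2O1
F7 | step 3 | allyl 3-formyl-2,4-dihydroxy-6-methylbenzoate | Cc1cc(O)c(C=O)c(O)c1C(=O)OCC=C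
F0 | step 13 | none | none
A1 | alternative 1 | methyl 2,4-bis(benzyloxy)-5-[3-(diethoxymethyl)-2-hydroxy-6-methyl-4-(triisopropylsilyloxy)benzoyloxy]-3,6-dimethylbenzoate | COC(=O)c1c(C)c(OC(=O)c2c(C)cc(O[Si](C(C)C)(C(C)C)C(C)C)c(C(OCC)OCC)c2O)c(OCc2ccccc2)c(C)c1OCc1ccccc1
A2 | alternative 1 | 2,4-bis(benzyloxy)-5-(methoxycarbonyl)-3,6-dimethylphenyl (E)-5-diazo-3-methyl-4-oxopent-2-enoate | COC(=O)c1c(C)c(OC(=O)/C=C(\C)C(=O)C=[N+]=[N-])c(OCc2ccccc2)c(C)c1OCc1ccccc1
A3 | alternative 1 | (3,3-diethoxyprop-1-ynyloxy)triisopropylsilane | CCOC(OCC)C#CO[Si](C(C)C)(C(C)C)C(C)C
A4 | alternative 1 | methyl 2,4-bis(benzyloxy)-5-hydroxy-3,6-dimethylbenzoate | COC(=O)c1c(C)c(O)c(OCc2ccccc2)c(C)c1OCc1ccccc1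
A5 | alternative 2 | methyl 2,4-bis(benzyloxy)-5-(2,4-dihydroxy-6-methylbenzoyloxy)-3,6-dimethylbenzoate | COC(=O)c1c(C)c(OC(=O)c2c(C)cc(O)cc2O)c(OCc2ccccc2)c(C)c1OCc1ccccc1
A6 | alternative 2 | 2,4-bis(benzyloxy)-5-(methoxycarbonyl)-3,6-dimethylphenyl 3,5,7-trioxooctanoate | COC(=O)c1c(C)c(OC(=O)CC(=O)CC(=O)CC(C)=O)c(OCc2ccccc2)c(C)c1OCc1ccccc1
A7 | alternative 3 | methyl 5-[2,4-bis(benzyloxy)-3-(1,3-dioxolan-2-yl)-6-methylbenzoyloxy]-2,4-dihydroxy-3,6-dimethylbenzoate | COC(=O)c1c(C)c(OC(=O)c2c(C)cc(OCc3ccccc3)c(C3OCCO3)c2OCc2ccccc2)c(O)c(C)c1O
A8 | alternative 3 | 4-methoxy-3-methyl-2,4-bis(trimethylsilyloxy)buta-1,3-dienyl 2,4-bis(benzyloxy)-3-(1,3-dioxolan-2-yl)-6-methylbenzoate (double-bond geometry not defined) | COC(O[Si](C)(C)C)=C(C)C(O[Si](C)(C)C)=COC(=O)c1c(C)cc(OCc2ccccc2)c(C2OCCO2)c1OCc1ccccc1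
A9 | alternative 3 | methyl but-2-ynoate | CC#CC(=O)OC
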